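A direct plan would join a furan (ring A) to an ynone by a MgI2 halo-aldol reaction to the iodoenone A1, close ring C by carbonylative lactonisation to the methylidene butenolide A2, form a cyclohexane by intramolecular furan Diels–Alder reaction and hydrogenation to the oxanorbornane lactone A3, and cut the C1–C6 bond by alkoxy-radical scission to the ten-membered lactol A4, to be acylated and dehydrated last.
Its weakest steps would be three. The halo-aldol would leave C8 to 1,3-induction from a tertiary carbinol whose two carbon groups differ little in size. The furan cycloaddition would be reversible and would leave the ring closure and C1, C4 and C6 to a tether conformation. The photochemical C1–C6 scission would be untested, would fall on the most advanced material, and would leave the 5E alkene to a final ionisation of a lactol ester.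

Plan of the new route
Cuts: C5=C6 (retron of a vinylogous aldol condensation), then C8–C9 (dithiane anion on a C9–C10 epoxide), then C1–O of ring A (epoxide opening by the C4 hydroxyl).
Ring C comes from but-2-yne-1,4-diol, vinylmagnesium chloride and CO2; C1–C5, C9, C10, C14 and C15 are the chain of (R)-linalool, whose carbinol carbon is C4.
Ring order: C (step 1), A (step 5), B (step 12).
Enabling feature: C6 is the γ-carbon of butenolide ring C (C5 of its 2-silyloxyfuran form), and the cis-2,5-disubstituted oxolane ring A holds the C5 aldehyde on C4 beside it. Ring B therefore closes by a polar C5–C6 aldol addition, and E1cB loss then funnels all aldol isomers into the 5E enol lactone.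
C8, C1 and C10 are set by reagent control; no cycloaddition, fragmentation or lactol is needed.

Key step: step 12

Assumptions: germacrane numbering is used throughout (ring B = C1–C10; ring A = C1–C4 plus the ether oxygen; ring C = C6, C7, C11, C12 plus the lactone oxygen; C13 on C11, C14 on C10, C15 on C4). Commercial (R)-(−)-linalool is taken as the single enantiomer.

Step 1
Reactants: 1 but-2-yne-1,4-diol; 2 vinylmagnesium chloride; 3 carbon dioxide
Product: 6 4-ethenyl-3-(hydroxymethyl)furan-2(5H)-one, via oxamagnesacycle 4 (not isolated), via hydroxy acid 5 (not isolated)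
Conditions: 2 (4.5 equiv), THF/cyclohexane, reflux, 16 h; CO2 (gas), −20 °C to rt; 2 M HCl, rt
Reagents that add atoms: none
Why: In this hydroxyl-directed anti-carbomagnesiation of a propargylic alkoxide the vinyl group adds to the alkyne carbon next to the chelating alkoxide and magnesium ends on the far carbon in a five-membered ring, so carboxylation places the carboxyl group cis to C6H2–O and acid closes butenolide ring C with the vinyl group (later C8) on C7 and the hydroxymethyl group (C13) on C11; the diol is symmetric, so no regiochemical question arises.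

Step 2
Reactants: 6 4-ethenyl-3-(hydroxymethyl)furan-2(5H)-one; 7 propane-1,3-dithiol
Product: 9 4-(1,3-dithian-2-yl)-3-(hydroxymethyl)furan-2(5H)-one, via formyl butenolide 8 (not isolated)
Conditions: O3, CH2Cl2/MeOH 5:1, −78 °C, stopped at the end point of Sudan red 7B; Me2S, −78 °C to rt; concentrate; 7 (1.2 equiv), BF3·OEt2 (0.3 equiv), CH2Cl2, 0 °C
Reagents that add atoms: ozone [O-][O+]=O (its oxygen stays only in 8)
Why: Ozonolysis should cleave the terminal alkene of the dienyl lactone in preference to the tetrasubstituted, ester-deactivated ring alkene, and Lewis-acid dithioacetalisation turns the sensitive aldehyde at once into the dithiane needed for Corey–Seebach umpolung at C8.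

Step 3
Reactants: 9 4-(1,3-dithian-2-yl)-3-(hydroxymethyl)furan-2(5H)-one
Product: 10 triisopropyl({4-(1,3-dithian-2-yl)-2-[(triisopropylsilyl)oxy]furan-3-yl}methoxy)silane
Conditions: iPr3SiOTf (2.3 equiv), Et3N (3 equiv), CH2Cl2, 0 °C to rt
Reagents that add atoms: triisopropylsilyl trifluoromethanesulfonate CC(C)[Si](OS(=O)(=O)C(F)(F)F)(C(C)C)C(C)C
Why: Soft enolisation (silyl dienol ether formation) converts the butenolide into the aromatic 2-silyloxyfuran, which removes the acidic C6 hydrogens so that only the dithiane C–H is left for lithiation, and the same reagent protects the primary C13 hydroxyl.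

Step 4
Reactants: 11 (R)-(−)-linalool
Product: 12 (2E,6R)-2,6-dimethylocta-2,7-diene-1,6-diol
Conditions: SeO2 (0.3 equiv), t-BuOOH (70% aq., 2.5 equiv), salicylic acid (0.1 equiv), CH2Cl2, rt, run to partial conversion; recovered 11 recycled
Reagents that add atoms: tert-butyl hydroperoxide CC(C)(C)OO (oxygen, relayed through SeO2)
Why: Selenium dioxide allylic oxidation (ene reaction, then [2,3]-sigmatropic shift) attacks the (E)-methyl group of the trisubstituted alkene (later C9) selectively and does not touch the tertiary carbinol centre (later C4).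

Step 5
Reactants: 12 (2E,6R)-2,6-dimethylocta-2,7-diene-1,6-diol
Product: 14 (2R)-2-[(2S,5R)-5-ethenyl-5-methyloxolan-2-yl]propane-1,2-diol, via epoxy alcohol 13 (not isolated)
Conditions: Ti(OiPr)4 (0.2 equiv), D-(−)-diethyl tartrate (0.25 equiv), t-BuOOH (2 equiv, in isooctane), 4 Å molecular sieves, CH2Cl2, −20 °C; then camphorsulfonic acid (0.1 equiv), 0 °C to rt
Reagents that add atoms: tert-butyl hydroperoxide CC(C)(C)OO
Why: In this Sharpless asymmetric epoxidation the D-(−)-tartrate catalyst should give the (2R,3R)-epoxide of the (E)-allylic alcohol (the tertiary vinyl carbinol reacts far more slowly), and 5-exo opening at the secondary epoxide carbon C1 by the C4 hydroxyl with inversion then gives the cis-2,5-disubstituted oxolane with C1 = S and the epoxide oxygen retained on C10 (R).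

Step 6
Reactants: 14 (2R)-2-[(2S,5R)-5-ethenyl-5-methyloxolan-2-yl]propane-1,2-diol
Product: 16 (2R)-2-[(2S,5R)-5-ethenyl-5-methyloxolan-2-yl]-2-methyloxirane, via primary tosylate 15 (not isolated)
Conditions: NaH (2.5 equiv), 1-(p-tolylsulfonyl)imidazole (1.1 equiv), THF, 0 °C to rt
Reagents that add atoms: 1-(p-tolylsulfonyl)imidazole Cc1ccc(cc1)S(=O)(=O)n1ccnc1 (the sulfonyl group stays only in 15)
Why: Selective sulfonylation of the primary alkoxide followed by intramolecular Williamson displacement by the tertiary alkoxide closes the terminal epoxide without breaking the C10–O bond, so C10 keeps its configuration.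

Step 7
Reactants: 10 triisopropyl({4-(1,3-dithian-2-yl)-2-[(triisopropylsilyl)oxy]furan-3-yl}methoxy)silane; 16 (2R)-2-[(2S,5R)-5-ethenyl-5-methyloxolan-2-yl]-2-methyloxirane
Product: 19 triethylsilyl ether of (2R)-1-{2-[5-(triisopropylsilyloxy)-4-(triisopropylsilyloxymethyl)furan-3-yl]-1,3-dithian-2-yl}-2-[(2S,5R)-5-ethenyl-5-methyloxolan-2-yl]propan-2-ol, via lithiated dithiane 17 (not isolated), via lithium alkoxide 18 (not isolated)
Conditions: 10, n-BuLi (1.05 equiv), THF/HMPA 10:1, −78 to −30 °C; 16 (1.2 equiv), −78 to 0 °C; Et3SiCl (1.5 equiv), 0 °C to rt; aq. NaHCO3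
Reagents that add atoms: n-butyllithium [Li]CCCC (lithium only in 17 and 18); chlorotriethylsilane CC[Si](Cl)(CC)CC
Why: In this Corey–Seebach dithiane alkylation the lithiated 2-aryl-1,3-dithiane opens the 2,2-disubstituted epoxide at its CH2 end (SN2), forming C8–C9 without touching C10, and silylation of the tertiary alkoxide in the same flask blocks later retro-aldol cleavage and lactol formation.

Step 8
Reactants: 19 dithiane adduct
Product: 21 4-{(3R)-3-[(2S,5R)-5-ethenyl-5-methyloxolan-2-yl]-3-(triethylsilyloxy)butanoyl}-3-(triisopropylsilyloxymethyl)furan-2(5H)-one, via dithianyl butenolide 20 (not isolated)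
Conditions: Bu4NF/AcOH 1:1 (1.1 equiv), THF, −78 °C; then MeI (10 equiv), CaCO3 (5 equiv), MeCN/H2O 9:1, 45 °C
Reagents that add atoms: water O
Why: Buffered fluoride should cleave only the silyl dienol ether, whose protonation at C6 returns the conjugated butenolide, and alkylative dithiane hydrolysis (S-methylation, then water) unveils the C8 ketone without oxidants that would attack the alkenes.

Step 9
Reactants: 21 C8 ketone
Product: 22 4-{(1S,3R)-3-[(2S,5R)-5-ethenyl-5-methyloxolan-2-yl]-1-hydroxy-3-(triethylsilyloxy)butyl}-3-(triisopropylsilyloxymethyl)furan-2(5H)-one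
Conditions: (R)-2-methyl-CBS-oxazaborolidine (0.3 equiv), catecholborane (1.8 equiv), toluene/CH2Cl2, −78 °C; MeOH, pH 7 buffer
Reagents that add atoms: none
Why: In this Corey–Bakshi–Shibata reduction the (R)-oxazaborolidine should bind the ketone with the sp2 butenolide arm as the large group and deliver hydride to the face that gives the 8S alcohol (reagent control), while catecholborane at low temperature leaves the vinyl group, the lactone and the silyl ethers alone.

Step 10
Reactants: 22 8S alcohol; 23 methacrylic anhydride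
Product: 24 (1S,3R)-3-[(2S,5R)-5-ethenyl-5-methyloxolan-2-yl]-1-[5-oxo-4-(triisopropylsilyloxymethyl)-2,5-dihydrofuran-3-yl]-3-(triethylsilyloxy)butyl 2-methylprop-2-enoate
Conditions: 23 (1.5 equiv), Et3N (3 equiv), DMAP (0.1 equiv), BHT (trace), CH2Cl2, 0 °C to rt
Reagents that add atoms: none
Why: DMAP-catalysed acylation of the only free hydroxyl installs the methacrylate with retention at C8.

Step 11
Reactants: 24 methacrylate
Product: 25 (1S,3R)-3-[(2S,5R)-5-formyl-5-methyloxolan-2-yl]-1-[5-oxo-4-(triisopropylsilyloxymethyl)-2,5-dihydrofuran-3-yl]-3-(triethylsilyloxy)butyl 2-methylprop-2-enoate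
Conditions: O3, CH2Cl2, −78 °C, stopped at the end point of Sudan red 7B; PPh3 (1.5 equiv), −78 °C to rt
Reagents that add atoms: ozone [O-][O+]=O
Why: Ozonolysis stopped at the indicator end point should cleave the isolated vinyl group, which reacts much faster with the electrophilic oxidant than the ester-conjugated methacrylate and butenolide alkenes, and C4 bears no hydrogen, so the aldehyde cannot epimerise.

Step 12
Reactants: 25 butenolide aldehyde
Product: 28 (1S,4R,8S,10R)-1,4-epoxy-5-hydroxy-8-(methacryloyloxy)-10-(triethylsilyloxy)-13-(triisopropylsilyloxy)germacr-7(11)-en-12,6-olide (C5/C6 epimers), via silyloxyfuran aldehyde 26 (not isolated), via silylated aldol 27 (not isolated)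
Conditions: 25 added over 10 h to Me3SiOTf (3 equiv) and iPr2NEt (4 equiv), CH2Cl2 (final 0.001 M), −20 to 0 °C; then 0.5 M aq. citric acid, 0 °C
Reagents that add atoms: trimethylsilyl trifluoromethanesulfonate C[Si](C)(C)OS(=O)(=O)C(F)(F)F (silicon only in 26 and 27)
Why: Soft enolisation (silyl triflate on the lactone carbonyl, amine at C6–H) turns the butenolide into its 2-trimethylsilyloxyfuran 26, whose C5 position (C6 of the target) adds to the silyl-activated C5 aldehyde in an intramolecular vinylogous Mukaiyama aldol reaction; the closest known reaction types are the one-pot silyl triflate/amine vinylogous aldol of butenolides with aldehydes and the silylative cycloaldolisation of butenolide aldehydes to five- to seven-membered carbocycles. Ring B (ten-membered, nine atoms along the ether bridge) closes in the exo-trig mode on the aldehyde carbonyl by forming C5–C6, a bond outside both ring A and ring C. The two new stereocentres C5 and C6 are not controlled and need not be, because C6 becomes sp2 and the C5 oxygen is lost in step 13, so all four isomers serve. The step needs γ- over α-attack, secured because C11 is fully substituted and silyloxyfurans react at C5, and it needs ring closure over oligomerisation, secured by slow addition to 0.001 M and by the cis-2,5-disubstituted oxolane, which turns the C4 aldehyde arm and the C1 arm toward each other. The aldehyde has no α-hydrogen and is the only carbonyl that the silyl triflate activates strongly, and the C8 ester and the C10 and C13 silyl ethers are poor leaving groups under amine-buffered conditions at low temperature.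

Step 13
Reactants: 28 macrocyclic aldol (C5/C6 epimers)
Product: 30 (1S,4R,5E,8S,10R)-1,4-epoxy-8-(methacryloyloxy)-10-(triethylsilyloxy)-13-(triisopropylsilyloxy)germacra-5,7(11)-dien-12,6-olide, via C5 mesylate 29 (not isolated)
Conditions: MsCl (2 equiv), Et3N (6 equiv), CH2Cl2, −20 to 0 °C; then DBU (1.5 equiv), 0 °C
Reagents that add atoms: methanesulfonyl chloride CS(=O)(=O)Cl (the sulfonyl group stays only in 29)
Why: Mesylation and E1cB elimination through the 2-oxidofuran (deprotonation at C6) form the C5=C6 enol-lactone bond: C6 becomes planar, either C5 epimer can set its mesylate perpendicular to that plane, and the bridged ring should let C4 lie only on the C7 side, so all aldol isomers converge on the 5E (ring-cis) alkene, with mesylate leaving far faster than the C13 silyloxy group.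

Step 14
Reactants: 30 protected dienolide; 31 acetic anhydride
Product: 33 (1S,4R,5E,8S,10R)-13-acetoxy-1,4-epoxy-10-hydroxy-8-(methacryloyloxy)germacra-5,7(11)-dien-12,6-olide (CNP0516045.1), via 10,13-diol 32 (not isolated)
Conditions: HF·pyridine, pyridine/THF, 0 °C to rt; aq. NaHCO3, extract, concentrate; 31 (1.3 equiv), pyridine, 0 °C
Reagents that add atoms: none
Why: Fluoride-mediated desilylation frees the C10 and C13 hydroxyls, and acetylation in pyridine should acylate the primary C13 hydroxyl but not the hindered tertiary C10 hydroxyl, with no base strong enough to disturb the allylic acetate or the enol lactone.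

## Compound list
1 | but-2-yne-1,4-diol | OCC#CCO | starting material
2 | vinylmagnesium chloride | C=C[Mg]Cl | starting material
3 | carbon dioxide | O=C=O | starting material
4 | 4-ethenyl-3-[(chloromagnesiooxy)methyl]-2,5-dihydro-1,2-oxamagnesole | C=CC1=C(CO[Mg]Cl)[Mg]OC1 | intermediate
5 | (2Z)-2,3-bis(hydroxymethyl)penta-2,4-dienoic acid | OC/C(C=C)=C(/CO)C(O)=O | intermediate
6 | 4-ethenyl-3-(hydroxymethyl)furan-2(5H)-one | C=CC1=C(CO)C(=O)OC1 | intermediate
7 | propane-1,3-dithiol | SCCCS | starting material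
8 | 4-(hydroxymethyl)-5-oxo-2,5-dihydrofuran-3-carbaldehyde | O=CC1=C(CO)C(=O)OC1 | intermediate
9 | 4-(1,3-dithian-2-yl)-3-(hydroxymethyl)furan-2(5H)-one | OCC1=C(C2SCCCS2)COC1=O | intermediate
10 | triisopropyl({4-(1,3-dithian-2-yl)-2-[(triisopropylsilyl)oxy]furan-3-yl}methoxy)silane | CC(C)[Si](OCc1c(O[Si](C(C)C)(C(C)C)C(C)C)occ1C1SCCCS1)(C(C)C)C(C)C | intermediate
11 | (R)-(−)-linalool | C=C[C@](C)(O)CCC=C(C)C | starting material
12 | (2E,6R)-2,6-dimethylocta-2,7-diene-1,6-diol | OC/C(C)=C/CC[C@@](C)(O)C=C | intermediate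
13 | [(2R,3R)-3-[(3R)-3-hydroxy-3-methylpent-4-en-1-yl]-2-methyloxiran-2-yl]methanol | OC[C@@]1(C)O[C@@H]1CC[C@@](C)(O)C=C | intermediate
14 | (2R)-2-[(2S,5R)-5-ethenyl-5-methyloxolan-2-yl]propane-1,2-diol | OC[C@@](C)(O)[C@@H]1CC[C@](C)(C=C)O1 | intermediate
15 | (2R)-2-[(2S,5R)-5-ethenyl-5-methyloxolan-2-yl]-2-hydroxypropyl 4-methylbenzenesulfonate | Cc1ccc(cc1)S(=O)(=O)OC[C@@](C)(O)[C@@H]1CC[C@](C)(C=C)O1 | intermediate
16 | (2R)-2-[(2S,5R)-5-ethenyl-5-methyloxolan-2-yl]-2-methyloxirane | C[C@@]1(CO1)[C@@H]1CC[C@](C)(C=C)O1 | intermediate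
17 | 2-lithio derivative of 10 | CC(C)[Si](OCc1c(O[Si](C(C)C)(C(C)C)C(C)C)occ1C1([Li])SCCCS1)(C(C)C)C(C)C | intermediate
18 | lithium (2R)-1-{2-[5-(triisopropylsilyloxy)-4-(triisopropylsilyloxymethyl)furan-3-yl]-1,3-dithian-2-yl}-2-[(2S,5R)-5-ethenyl-5-methyloxolan-2-yl]propan-2-olate | CC(C)[Si](OCc1c(O[Si](C(C)C)(C(C)C)C(C)C)occ1C1(SCCCS1)C[C@@](C)(O[Li])[C@@H]1CC[C@](C)(C=C)O1)(C(C)C)C(C)C | intermediate
19 | triethylsilyl ether of (2R)-1-{2-[5-(triisopropylsilyloxy)-4-(triisopropylsilyloxymethyl)furan-3-yl]-1,3-dithian-2-yl}-2-[(2S,5R)-5-ethenyl-5-methyloxolan-2-yl]propan-2-ol | CC(C)[Si](OCc1c(O[Si](C(C)C)(C(C)C)C(C)C)occ1C1(SCCCS1)C[C@@](C)(O[Si](CC)(CC)CC)[C@@H]1CC[C@](C)(C=C)O1)(C(C)C)C(C)C | intermediate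
20 | 4-{2-[(2R)-2-[(2S,5R)-5-ethenyl-5-methyloxolan-2-yl]-2-(triethylsilyloxy)propyl]-1,3-dithian-2-yl}-3-(triisopropylsilyloxymethyl)furan-2(5H)-one | O=C1OCC(C2(SCCCS2)C[C@@](C)(O[Si](CC)(CC)CC)[C@@H]2CC[C@](C)(C=C)O2)=C1CO[Si](C(C)C)(C(C)C)C(C)C | intermediate
21 | 4-{(3R)-3-[(2S,5R)-5-ethenyl-5-methyloxolan-2-yl]-3-(triethylsilyloxy)butanoyl}-3-(triisopropylsilyloxymethyl)furan-2(5H)-one | O=C1OCC(C(=O)C[C@@](C)(O[Si](CC)(CC)CC)[C@@H]2CC[C@](C)(C=C)O2)=C1CO[Si](C(C)C)(C(C)C)C(C)C | intermediate
22 | 4-{(1S,3R)-3-[(2S,5R)-5-ethenyl-5-methyloxolan-2-yl]-1-hydroxy-3-(triethylsilyloxy)butyl}-3-(triisopropylsilyloxymethyl)furan-2(5H)-one | O=C1OCC([C@@H](O)C[C@@](C)(O[Si](CC)(CC)CC)[C@@H]2CC[C@](C)(C=C)O2)=C1CO[Si](C(C)C)(C(C)C)C(C)C | intermediate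
23 | methacrylic anhydride | C=C(C)C(=O)OC(=O)C(C)=C | starting material
24 | (1S,3R)-3-[(2S,5R)-5-ethenyl-5-methyloxolan-2-yl]-1-[5-oxo-4-(triisopropylsilyloxymethyl)-2,5-dihydrofuran-3-yl]-3-(triethylsilyloxy)butyl 2-methylprop-2-enoate | O=C1OCC([C@@H](OC(=O)C(C)=C)C[C@@](C)(O[Si](CC)(CC)CC)[C@@H]2CC[C@](C)(C=C)O2)=C1CO[Si](C(C)C)(C(C)C)C(C)C | intermediate
25 | (1S,3R)-3-[(2S,5R)-5-formyl-5-methyloxolan-2-yl]-1-[5-oxo-4-(triisopropylsilyloxymethyl)-2,5-dihydrofuran-3-yl]-3-(triethylsilyloxy)butyl 2-methylprop-2-enoate | O=C1OCC([C@@H](OC(=O)C(C)=C)C[C@@](C)(O[Si](CC)(CC)CC)[C@@H]2CC[C@](C)(C=O)O2)=C1CO[Si](C(C)C)(C(C)C)C(C)C | intermediate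
26 | 2-(trimethylsilyloxy)furan form of 25 | C[Si](C)(C)Oc1occ([C@@H](OC(=O)C(C)=C)C[C@@](C)(O[Si](CC)(CC)CC)[C@@H]2CC[C@](C)(C=O)O2)c1CO[Si](C(C)C)(C(C)C)C(C)C | intermediate
27 | 5-O-trimethylsilyl ether of 28 (C5/C6 epimers) | C=C(C)C(=O)O[C@H]1C[C@@](C)(O[Si](CC)(CC)CC)[C@@H]2CC[C@](C)(C(O[Si](C)(C)C)C3OC(=O)C(CO[Si](C(C)C)(C(C)C)C(C)C)=C31)O2 | intermediate
28 | (1S,4R,8S,10R)-1,4-epoxy-5-hydroxy-8-(methacryloyloxy)-10-(triethylsilyloxy)-13-(triisopropylsilyloxy)germacr-7(11)-en-12,6-olide (C5/C6 epimers) | C=C(C)C(=O)O[C@H]1C[C@@](C)(O[Si](CC)(CC)CC)[C@@H]2CC[C@](C)(C(O)C3OC(=O)C(CO[Si](C(C)C)(C(C)C)C(C)C)=C31)O2 | intermediate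
29 | 5-O-methanesulfonate of 28 (C5/C6 epimers) | C=C(C)C(=O)O[C@H]1C[C@@](C)(O[Si](CC)(CC)CC)[C@@H]2CC[C@](C)(C(OS(C)(=O)=O)C3OC(=O)C(CO[Si](C(C)C)(C(C)C)C(C)C)=C31)O2 | intermediate
30 | (1S,4R,5E,8S,10R)-1,4-epoxy-8-(methacryloyloxy)-10-(triethylsilyloxy)-13-(triisopropylsilyloxy)germacra-5,7(11)-dien-12,6-olide | C=C(C)C(=O)O[C@H]1C[C@@](C)(O[Si](CC)(CC)CC)[C@@H]2CC[C@](C)(/C=C3/OC(=O)C(CO[Si](C(C)C)(C(C)C)C(C)C)=C31)O2 | intermediate
31 | acetic anhydride | CC(=O)OC(C)=O | starting material
32 | (1S,4R,5E,8S,10R)-1,4-epoxy-10,13-dihydroxy-8-(methacryloyloxy)germacra-5,7(11)-dien-12,6-olide | C=C(C)C(=O)O[C@H]1C[C@@](C)(O)[C@@H]2CC[C@](C)(/C=C3/OC(=O)C(CO)=C31)O2 | intermediate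
33 | (1S,4R,5E,8S,10R)-13-acetoxy-1,4-epoxy-10-hydroxy-8-(methacryloyloxy)germacra-5,7(11)-dien-12,6-olide (CNP0516045.1) | C=C(C)C(=O)O[C@H]1C[C@@](C)(O)[C@@H]2CC[C@](C)(/C=C3/OC(=O)C(COC(C)=O)=C31)O2 | target

Total step count: 14. Longest linear sequence: 11 steps (steps 1–3 and 7–14, or steps 4–6 and 7–14).

Steps most likely to fail

Step 12. The ten-membered ring may not close: transannular strain and the neopentyl position of the aldehyde may let intermolecular aldol addition and oligomerisation win, and the silyl triflate may ionise the C8 ester or the C13 silyl ether next to the electron-rich silyloxyfuran. The fallback is a Horner–Wadsworth–Emmons ring closure that sets out from 24 and comes back at 30, replacing steps 11–13. Compound 24 would be silylated (iPr3SiOTf, Et3N) to its 2-(triisopropylsilyloxy)furan F1. Bromination at C6 with N-bromosuccinimide at −78 °C would give the 5-bromobutenolide F2, and heating with triethyl phosphite (Michaelis–Arbuzov reaction) would give the C6 diethyl phosphonate F3. Ozonolysis of the vinyl group as in step 11 would give the phosphonate aldehyde F4. LiCl with iPr2NEt in MeCN at 0.001 M (Masamune–Roush conditions) would then close ring B directly as the C5=C6 alkene 30.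

Step 7. The tertiary dithiane anion may be too hindered for SN2 attack at the epoxide CH2 next to quaternary C10; the epoxide may isomerise to an allylic alcohol under the basic conditions, or the ambident anion may be alkylated on the furan ring. The fallback is a reductive cross-electrophile acylation that sets out from 6 and 16 and comes back at 21, replacing steps 2, 3, 7 and 8. Compound 6 would be silylated (iPr3SiCl, imidazole) to the silyl ether F5, ozonised to the formyl butenolide F6, oxidised with NaClO2 to the carboxylic acid F7 and converted with oxalyl chloride into the acid chloride F8. Epoxide 16 would be opened with LiI/AcOH to the iodohydrin F9 and silylated (Et3SiOTf, 2,6-lutidine) to the iodide F10. NiCl2·glyme with 4,4'-di-tert-butyl-2,2'-bipyridine and zinc powder in N,N-dimethylacetamide would join F8 and F10 through the C9 radical to ketone 21.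

Step 9. Facial discrimination may be poor, because both flanks of the C8 ketone are bulky (a neopentyl-type CH2 and an ortho-substituted butenolide). The fallback is correction by inversion, setting out from 21 and coming back at 24. An unselective Luche reduction (NaBH4, CeCl3, MeOH, −78 °C) would give 22 together with its 8R epimer F11. After separation, 22 would go on through step 10, and F11 would be esterified with methacrylic acid under Mitsunobu conditions (PPh3, diisopropyl azodicarboxylate) with inversion at C8, so both epimers converge on 24.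

Further compounds
F1 | step 12 | 2-(triisopropylsilyloxy)furan form of 24 | CC(C)[Si](Oc1occ([C@@H](OC(=O)C(C)=C)C[C@@](C)(O[Si](CC)(CC)CC)[C@@H]2CC[C@](C)(C=C)O2)c1CO[Si](C(C)C)(C(C)C)C(C)C)(C(C)C)C(C)C
F2 | step 12 | C6-bromo derivative of 24 (5-bromofuran-2(5H)-one; C6 epimers) | O=C1OC(Br)C([C@@H](OC(=O)C(C)=C)C[C@@](C)(O[Si](CC)(CC)CC)[C@@H]2CC[C@](C)(C=C)O2)=C1CO[Si](C(C)C)(C(C)C)C(C)C
F3 | step 12 | C6-diethoxyphosphoryl derivative of 24 (C6 epimers) | O=C1OC(P(=O)(OCC)OCC)C([C@@H](OC(=O)C(C)=C)C[C@@](C)(O[Si](CC)(CC)CC)[C@@H]2CC[C@](C)(C=C)O2)=C1CO[Si](C(C)C)(C(C)C)C(C)C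
F4 | step 12 | C6-diethoxyphosphoryl derivative of 25 (C6 epimers) | O=C1OC(P(=O)(OCC)OCC)C([C@@H](OC(=O)C(C)=C)C[C@@](C)(O[Si](CC)(CC)CC)[C@@H]2CC[C@](C)(C=O)O2)=C1CO[Si](C(C)C)(C(C)C)C(C)C
F5 | step 7 | 4-ethenyl-3-(triisopropylsilyloxymethyl)furan-2(5H)-one | C=CC1=C(CO[Si](C(C)C)(C(C)C)C(C)C)C(=O)OC1
F6 | step 7 | 5-oxo-4-(triisopropylsilyloxymethyl)-2,5-dihydrofuran-3-carbaldehyde | O=CC1=C(CO[Si](C(C)C)(C(C)C)C(C)C)C(=O)OC1
F7 | step 7 | 5-oxo-4-(triisopropylsilyloxymethyl)-2,5-dihydrofuran-3-carboxylic acid | OC(=O)C1=C(CO[Si](C(C)C)(C(C)C)C(C)C)C(=O)OC1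
F8 | step 7 | 5-oxo-4-(triisopropylsilyloxymethyl)-2,5-dihydrofuran-3-carbonyl chloride | ClC(=O)C1=C(CO[Si](C(C)C)(C(C)C)C(C)C)C(=O)OC1
F9 | step 7 | (2S)-2-[(2S,5R)-5-ethenyl-5-methyloxolan-2-yl]-1-iodopropan-2-ol | IC[C@@](C)(O)[C@@H]1CC[C@](C)(C=C)O1
F10 | step 7 | triethylsilyl ether of F9 | IC[C@@](C)(O[Si](CC)(CC)CC)[C@@H]1CC[C@](C)(C=C)O1
F11 | step 9 | 4-{(1R,3R)-3-[(2S,5R)-5-ethenyl-5-methyloxolan-2-yl]-1-hydroxy-3-(triethylsilyloxy)butyl}-3-(triisopropylsilyloxymethyl)furan-2(5H)-one (8R epimer of 22) | O=C1OCC([C@H](O)C[C@@](C)(O[Si](CC)(CC)CC)[C@@H]2CC[C@](C)(C=C)O2)=C1CO[Si](C(C)C)(C(C)C)C(C)C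
A1 | direct plan | (Z)-3-[(1S,3R)-1,3-dihydroxy-3-(5-methylfuran-2-yl)butyl]-5-hydroxy-4-iodopent-3-en-2-one | CC(=O)/C([C@@H](O)C[C@@](C)(O)c1ccc(C)o1)=C(\I)CO
A2 | direct plan | 4-[(1S,3R)-1,3-dihydroxy-3-(5-methylfuran-2-yl)butyl]-3-(hydroxymethyl)-5-methylidenefuran-2(5H)-one | C=C1OC(=O)C(CO)=C1[C@@H](O)C[C@@](C)(O)c1ccc(C)o1
A3 | direct plan | (1R,4R,6R,8S,10R)-1,4-epoxy-8,10,13-trihydroxy-1,6-cyclogermacr-7(11)-en-12,6-olide | C[C@]12CC[C@@]3(O1)[C@](C)(O)C[C@H](O)C4=C(CO)C(=O)O[C@@]34C2
A4 | direct plan | (1S,4R,8S,10R)-1,4-epoxy-6,8,10,13-tetrahydroxygermacr-7(11)-en-12,6-olide (C6 epimers) | O[C@H]1C[C@@](C)(O)[C@@H]2CC[C@](C)(CC3(O)OC(=O)C(CO)=C31)O2
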